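Read the last midnight reading first. The next move starts from it.

| flask | solid substrate | reagent | temperature | remark | time |
|---|---|---|---|---|---|
| midnight | 0.76 M | 1.14 M | 25 °C | the very flask that is asked about, followed so far |  |
| autumn | 0.76 M | 1.7 M | 25 °C | run made earlier |  |
| flask | 0.76 M | 1.14 M | 25 °C |  | 8.0 d |

| run | time / h | target / % | solid substrate / % |
|---|---|---|---|
| midnight | 10.0 | 5.0 | 86.7 |
| midnight | 30.0 | 16.1 | 62.5 |
| midnight | 60.0 | 29.1 | 28.0 |
| midnight | 72.0 | 32.7 | 14.9 |
| midnight | 120 | 37.9 | 0.1 |
| midnight | 144 | 38.1 | 0 |
| midnight | 192 | 38.0 | 0 |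
| autumn | 4.00 | 2.3 | 94.3 |
| autumn | 8.00 | 5.1 | 88.7 |
| autumn | 12.0 | 7.9 | 83.9 |
| autumn | 15.0 | 9.4 | 79.2 |
| autumn | 20.0 | 13.1 | 73.2 |
| autumn | 25.0 | 15.3 | 65.9 |
| autumn | 30.0 | 18.3 | 60.2 |

(readings scatter by 0.3 percentage points)

- target, in percent of the solid substrate first charged, at 8.0 d
- what to do for the largest gain in target; "none" if nothing gains more than 2 percentage points (red / amber / violet / none)
- target present, in percent of the solid substrate first charged, after red
- target present, in percent of the solid substrate first charged, after violet

- red: at 8.0 d raise the temperature by 10 K, then wait 2.5 d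
- amber: at 8.0 d add reagent, 50.0% of the amount charged, then wait 2.5 d
- violet: change nothing and wait 2.5 d more

- the volume of additions can be left aside
- the numbers in the tables scatter with a standard deviation of 0.3 percentage points
- at the start none of the solid substrate is in solution
- a reading or a percentage of target counts all its forms, free or not
- the earlier runs do not show what temperature does; that part of a forecast is a guess

1. Fix the time. The midnight run is the flask asked about, and its last reading, at 192 h, falls on 8.0 d. Take "now" from it: target 38.0%, solid substrate 0%.

2. Follow one molecule of solid substrate. In the midnight flask 38.0% is φ, the target found per solid substrate lost.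

3. Don't treat φ as a constant. At 30.0 h the midnight flask reads 42.9%, and at 30.0 h the autumn flask, with more reagent, reads 46.0%. So φ belongs to a recipe and a moment.

4. Price waiting. Treat solid substrate as the limiting reagent: the gain on offer from solid is φ times the solid left, 0 percentage points, less than 2 points. Amber multiplies the same 0%, whatever it does to φ.

5. Check the plateau, since these readings do not show dissolved substrate. The midnight target reads 37.9%, 38.1%, 38.0%, flat within a scatter of 0.3 points.

6. Decide as my own reckoning: add no reagent and leave the flask. Heat stays a guess, since no run shows temperature.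

7. Compare the forecast, which agrees: now 38% (37.6% to 38.4%), best none, red 38% (35.5% to 40%), violet 38% (37.5% to 38.5%). In its words, “the plateau looks like substrate exhaustion, not equilibrium”.

8. The flask gives 38.1% and best none. Red reaches 39.8%, a gain of 1.7 points, less than 2 points; violet stays at 38.1%. A fit of one reversible step, solid substrate with reagent, answers amber, yet amber gains 0 points.

    solid substrate ⇌ dissolved substrate, rate k1*(cs1 - [dissolved substrate]) while solid is left; crystals form when [dissolved substrate] > cs1 (solubility = 0.130 M, k = 0.00160 min⁻¹)
    dissolved substrate + reagent → target (k = 0.00410 M⁻¹ min⁻¹, Ea = 59.0 kJ mol⁻¹)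
    dissolved substrate + target → side product (k = 0.00260 M⁻¹ min⁻¹, Ea = 62.0 kJ mol⁻¹)
    solid product ⇌ target, rate k4*(cs4 - [target]) while solid is left; crystals form when [target] > cs4 (solubility = 0.340 M, k = 0.0640 min⁻¹)
    target ⇌ isomer of the product (K = 0.940, k = 0.00500 min⁻¹, Ea = 99.0 kJ mol⁻¹, ΔH = −7.00 kJ mol⁻¹)
    (constants at 25 °C)

9. In the flask, φ times the solid at 192 h is 0 points, and violet gains 0 points. A neighbour charged with 3.0 M of solid substrate, its other charges and the time held, keeps 50.1% solid at 192 h and holds 10.7% target, so its φ is 21.4%, less than the 38.0% read from the midnight flask.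

The earlier runs and the new flask are calculated for substances that don't exist, and the scatter is random.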